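Follow the G. In the new flasks L stands at 13.2 mM against 12 mM of G, so G is the limiting reagent, and I keep its books in fractions of the charge.

| flask | G | L | temperature | remark | time |
|---|---|---|---|---|---|
| larch | 12 mM | 13.2 mM | −15 °C | run made earlier |  |
| alder | 12 mM | 8.8 mM | 0 °C | run made earlier |  |
| ash | 12 mM | 20 mM | −15 °C | run made earlier |  |
| spring | 12 mM (fed, over 15 h) | 13.2 mM |  | the addition at −40 °C, then warmed to 0 °C; the feed brings no volume worth counting | 40 h |
| autumn | 12 mM (fed, over 4.0 h) | 13.2 mM | 0 °C | all else is in the flask from the start; the feed brings no volume worth counting | 40 h |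
| summer | 12 mM (in portions, 2, over 15 h) | 13.2 mM | 0 °C | first portion at the start, last at 15 h | 40 h |
| dawn | 12 mM (fed, over 15 h) | 13.2 mM | 0 °C | all else is in the flask from the start; the feed brings no volume worth counting | 40 h |
| noon | 12 mM | 13.2 mM | 0 °C | everything together at the start | 40 h |

| run | time / h | J / % | E / % |
|---|---|---|---|
| larch | 12.0 | 34 | 1 |
| larch | 25.0 | 43 | 3 |
| larch | 40.0 | 46 | 0 |
| larch | 48.0 | 50 | 1 |
| alder | 4.00 | 30 | 0 |
| alder | 12.0 | 41 | 1 |
| alder | 20.0 | 45 | 4 |
| alder | 30.0 | 49 | 10 |
| ash | 5.00 | 24 | 0 |
| ash | 12.0 | 41 | 4 |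
| ash | 30.0 | 48 | 0 |
| ash | 60.0 | 56 | 1 |

(standard deviation of a reading: 2 percentage points)

- percent here means G units held: one Z counts as two
- what is said of J includes Z
- reactions considered so far: G + L -> J + X; G + J <-> Z; J -> E
- in an amount of J, one Z counts as one J

- the flask that comes out highest in share of J in J plus E, or "all alike" when all lie within 1.5 percentage points (spring / autumn / summer / dawn / noon / all alike)
- share of J in J plus E at the end, spring
- share of J in J plus E at the end, autumn
- share of J in J plus E at the end, summer
- share of J in J plus E at the end, dawn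
- share of J in J plus E at the end, noon

My ledger at 0 °C is the alder run, though alder holds less L than the new flasks, so its curve is borrowed. At 30.0 h alder reads 49% in J and 10% in E, and the remaining 41.0% is G, free or sitting as the second unit of Z. That last entry can still pass into J by way of L, while E is J already lost. Between 12.0 h and 30.0 h E gains 9 percentage points while J reads about 45%. So I define the leak, the fraction of the J standing, Z included, that passes to E each hour: 0.0111 h⁻¹. It is a reading, and each E in it carries a scatter of 2 points.

Next I replace the rising J curve by its mean, 41.2% over the alder readings, and charge E as leak times mean J times the hours G has spent warm. Noon gets the full 40 h, so E comes to 18.3%. Dawn and summer receive their G on average at the middle of 15 h, so they get 14.9%, and autumn, fed over 4.0 h, gets 17.4%. Spring I count as idle until warmed, since larch, at −15 °C, shows E of 1% at 48.0 h, which leaves 11.5%. Holding J at 49%, my shares are spring 81.0%, dawn and summer 76.7%, autumn 73.8%, noon 72.8%.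

The forecast differs from mine. It gives spring 87%, autumn 77%, summer 76%, dawn 76%, noon 77%, and picks spring, on the ground that “In spring almost nothing happens during the cold addition”.

The flasks give spring 83.1%, autumn 71.0%, summer 76.1%, dawn 77.2%, noon 69.0%, so spring comes highest.

    G + L → J + X (k = 16.0 M⁻¹ h⁻¹, Ea = 56.0 kJ mol⁻¹)
    G + J ⇌ Z, settled at all times (K = 2900 M⁻¹, ΔH = −77.0 kJ mol⁻¹)
    J → E (k = 0.0380 h⁻¹, Ea = 84.0 kJ mol⁻¹)
    (constants at 0 °C)

My flat mean put E in noon at 18.3% against the simulated 21.0%, and in spring at 11.5% against 10.4%. Neither flask is at rest at 40 h, which is shorter than the leak's time 90.1 h. At 400 h the share is 0.453% in spring and 0.343% in noon, with E at 99.2% in spring. Noon left until 4.0 d tests the leak: from the simulated 46.7% of J at 40.0 h it gives 25.1%. The computed flask holds 27.3%, with a share of 33.4%.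

All runs were computed on assumed constants, and the scatter is random.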